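## Analysis of the target

Target 34 is an octaphenolic stilbenoid trimer built on a benzene ring A (atoms A1–A6) that carries a substituent on every carbon except A2. Ring A is fused at A1/A6 to a dihydrofuran (O–Ca–Cb, with a 4-hydroxyphenyl group on Ca), at A3/A4 to a second dihydrofuran (O–Ce–Cd, with a 4-hydroxyphenyl group on Ce and the 3,5-dihydroxyphenyl ring D on Cd) and at A5/A6 to a seven-membered carbocycle A6–Cb–B1–B6–Cc–Cf–A5, which contains the resorcinol ring B (oxygens on B3 and B5), the methine Cc bearing the 2,4-dihydroxyphenyl ring C, and the methylene Cf. There are five stereocentres: Ca (S) and Cb (S) are trans on the first furan, Cd (R) and Ce (R) are trans on the second, and Cc (S) has its hydrogen on the face of the seven-membered ring opposite to Cb–H, so that ring C and Cb–H are syn. The two furans are both trans but of opposite absolute sense and are separated by the flat ring A, so neither can be expected to control the other. Sensitive features are the eight free phenols, the two para-oxygenated benzylic aryl ether bonds (Ca–O and Ce–O), which ionise in acid, and the doubly benzylic C–H bonds at Cb and Cc. The synthesis is hard because ring A is crowded and because ring B has an awkward substitution pattern: B6 is ortho/para to both oxygens, but B1, which must bond to the hindered Cb, is meta to both, so attaching a preformed resorcinol to Cb by electrophilic substitution is electronically mismatched. The plan rests on the observation that ring B has two adjacent carbon substituents (on B1 and B6) and oxygens on B3 and B5, which is exactly the pattern produced by a [4+2] addition of a 1,3-dioxygenated butadiene to an alkyne that carries Cb at one end and an aroyl group (the later Cc with ring C) at the other.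

## Retrosynthetic reasoning

**Phenols and Ce.** The eight phenols of 34 are unmasked last from the octamethyl ether 33 by Lewis-acid ether cleavage, because methyl ethers survive every earlier operation. 33 is traced back to its Ce epimer 32. The trans arrangement of a 2-(4-alkoxyphenyl)dihydrofuran is the thermodynamic one and is reached by reversible acid ionisation of the Ce–O bond, so only Cd has to be set by a reagent.

**Second furan.** In 32 the Cd–Ce bond is cut. It is formed by insertion of a diaryl carbene, generated from hydrazone 30, into the benzylic C–H of a 4-methoxybenzyl ether on A3. This closes the furan, brings in ring D already attached to Cd, and lets a chiral catalyst decide Cd. The ether methylene becomes Ce, so the group that protected the A3 oxygen ends up in the skeleton. Hydrazone 30 is cut at A4–Cd into aryl bromide 26 and nitrile 27. A nitrile is chosen because its adduct with the aryllithium is an N–H imine (29), which exchanges with hydrazine where a di-ortho-substituted diaryl ketone would not condense.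

**Seven-membered ring and Cc.** The Cc–H bond of 26 is traced to the tertiary carbinol 24 by ionic hydrogenation through cation 25. The Cf–Cc bond of 24 is then cut to give benzylic bromide 23 and its diaryl ketone. The forward reaction is a reductive Barbier closure, for which the ketone must sit ortho to the Cb-bearing carbon of ring B. The bromide 23 comes from silyl ether 22. The aryl bromide on A4 is a spectator here and is the handle for the second furan.

**Ring B (key disconnection).** The methyl ether 22 comes from phenol 21, and in 21 the bonds B1–B2 and B5–B6 are cut. This removes the whole of ring B and leads to ynone 16 and diene 18. Cutting here means the crowded B1–Cb bond never has to be made on an arene: it is the alkyne–Cb bond, present from the start. Both ring-B oxygens and the ketone arrive in their final positions.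

**Ynone.** 16 is the oxidation product of propargylic alcohol 15, so the base-sensitive ynone is generated under neutral conditions. 15 is cut between the alkyne and the carbinol carbon into the acetylide 14 of alkyne 12 and aldehyde 13. 12 is the one-carbon homologue of aldehyde 11, which derives from the trans ester 10.

**First furan.** 10 is the C3 epimer of the cis ester 9. In 9 the Ca–Cb bond is cut: it is formed by intramolecular carbene C–H insertion of diazo ester 8 into the benzylic C–H of the 4-methoxybenzyl ether on A1. A chiral catalyst fixes Ca, and base equilibration then sets Cb trans.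

**Ring A.** Diazo ester 8 comes from aryl acetate 7 by diazo transfer, and 7 from 6 by bromination at A4. The acetate side chain of 6 is attached by cross-coupling at the bromide of 5, which is the silyl ether of 4. 4 is the monobromide of the symmetric bis(4-methoxybenzyl) ether 3, made from 1 and two equivalents of 2. Starting symmetric avoids any desymmetrisation of the two phenols: the two ring positions ortho to the hydroxymethyl group are equivalent and are functionalised one after the other, and the two benzyl ethers later become Ca and Ce with their aryl groups.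

## Alternatives that were turned down

**Alternative 1: aryne insertion into an indanone keto ester.**
- Disconnection: both bonds from ring B to the seven-membered ring (B1–Cb and B6–Cc).
- Forward key step: the enolate of the ring-A indan-2-one 1-carboxylate A2 adds to the dimethoxy aryne released from silyl triflate A3. The aryl anion then attacks the ketone and the five-membered ring opens to the seven-membered keto ester A1.
- For: it is convergent, makes two C–C bonds and the seven-membered ring at once, and brings ring B in intact. The methoxy group next to the aryne bond directs the enolate to the correct carbon. On step count to the carbocyclic skeleton it is stronger than the chosen route.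
- Against: A1 is racemic and its Cb, placed between two arenes and an ester, is configurationally labile, with no handle for asymmetric induction. Ca, its aryl group and the furan would have to be built afterwards from the ester with both relative and absolute control. Cc arrives as a ketone next to the enolisable Cf.
- Comparison: the chosen route offers, in place of this brevity, Ca and Cb set by a catalyst on a simple substrate before any crowding exists.

**Alternative 2: oxidative aryl shift of a flavanone.**
- Disconnection: the A4–Cd bond, formed by migration of ring A.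
- Forward key step: a trivalent iodine oxidant in an acidic orthoester medium attacks the enol ether of the ring-A-fused flavanone A5 at C3. Ring A shifts from the carbonyl carbon to C3 and the pyranone contracts to the trans dihydrofuran ester A4.
- For: the trans relationship follows from the mechanism, so no epimerisation step is needed, and Ce can be set at the flavanone stage. On that point it is stronger than the chosen second-furan sequence.
- Against: A4 carries a methyl ester where the target has ring D, so a second arene would have to be built or introduced at Cd over several steps. The oxidant meets four electron-rich arenes and the benzhydrylic Cb–H and Cc–H bonds. Acid can open the flavanone to a chalcone and erode Ce. It also offers nothing for ring B or the seven-membered ring.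
- Comparison: the chosen route attaches Cd with ring D already on it in one C–C bond formation.

**Alternative 3: sulfur dioxide extrusion from an eight-membered sulfone.**
- Disconnection: the Cf–Cc bond, formed as a double bond by ring contraction.
- Forward key step: under Ramberg–Bäcklund conditions the benzylic sulfone A7 is halogenated, closes to the episulfone and loses SO2 to give the triaryl cycloheptene A6.
- For: it avoids a nucleophilic addition to a hindered diaryl ketone, and the alkene A6 allows catalyst-controlled hydrogenation at Cc. On both points it is as strong as or stronger than the Barbier closure and ionic reduction used here.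
- Against: it presupposes ring B already attached to Cb, which is the bond that is hardest to make. It needs a secondary diarylmethyl leaving group at Cc and an eight-membered sulfide closure. It spends four operations (sulfide, oxidation, contraction, hydrogenation) on one C–C bond, and the hydrogenation must spare the aryl bromide.
- Comparison: the chosen strategy builds ring B and delivers the ketone where the ring is closed. The alkene option is kept in reserve as a fallback through F5, the 4-methoxybenzyl analogue of A6.

Key step: step 13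

## Route

Abbreviations and labels: TBS = tert-butyldimethylsilyl; PMB = 4-methoxybenzyl. Atom labels (A1–A6, B1–B6, Ca–Cf, rings C and D) are those of the analysis. "Core" means ring A with the first dihydrofuran, the seven-membered ring and ring B.

Assumption: Rh2(R-PTAD)4 is taken to give the (R) configuration at Cd in 32. If this sense of induction proves opposite, the enantiomeric catalyst is used. In step 7 whichever enantiomer of Rh2(PTTL)4 delivers the (2S) cis ester 9 is taken.

Relative to the simplest form of the key-step substrates, the A3 oxygen is carried as a PMB ether instead of a methyl ether, because its methylene is needed later as Ce.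

Step 1
Reactants: 1 3,5-dihydroxybenzyl alcohol; 2 4-methoxybenzyl chloride
Product: 3 [3,5-bis(4-methoxybenzyloxy)phenyl]methanol
Conditions: 2 (2.2 equiv), K2CO3, KI (cat.), acetone, reflux
Reagents that add atoms: 4-methoxybenzyl chloride (the second equivalent of 2), COc1ccc(CCl)cc1
Why: Twofold Williamson etherification, one molecule of 2 for each phenol; K2CO3 deprotonates only the phenols, so the benzylic alcohol stays free.

Step 2
Reactants: 3 [3,5-bis(4-methoxybenzyloxy)phenyl]methanol
Product: 4 [2-bromo-3,5-bis(4-methoxybenzyloxy)phenyl]methanol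
Conditions: NBS (1.0 equiv), MeCN, 0 °C
Reagents that add atoms: N-bromosuccinimide, O=C1CCC(=O)N1Br
Why: Electrophilic aromatic bromination of a 3,5-dialkoxybenzyl alcohol goes to C2 (para to one ether, ortho to the other) in preference to the more crowded carbon between the two oxygens; one equivalent at 0 °C should avoid the 2,6-dibromide.

Step 3
Reactants: 4 [2-bromo-3,5-bis(4-methoxybenzyloxy)phenyl]methanol
Product: 5 [2-bromo-3,5-bis(4-methoxybenzyloxy)benzyloxy](tert-butyl)dimethylsilane
Conditions: TBSCl, imidazole, DMF, rt
Reagents that add atoms: tert-butyldimethylsilyl chloride, CC(C)(C)[Si](C)(C)Cl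
Why: Standard silylation of a primary alcohol; the TBS ether masks the future Cf through the carbene and organometallic steps.

Step 4
Reactants: 5 [2-bromo-3,5-bis(4-methoxybenzyloxy)benzyloxy](tert-butyl)dimethylsilane
Product: 6 methyl 2-[2-(tert-butyldimethylsilyloxymethyl)-4,6-bis(4-methoxybenzyloxy)phenyl]acetate
Conditions: BrZnCH2CO2Me (from BrCH2CO2Me and Zn), Pd2(dba)3, XPhos, THF, 65 °C
Reagents that add atoms: (2-methoxy-2-oxoethyl)zinc bromide, COC(=O)C[Zn]Br (made from methyl bromoacetate, COC(=O)CBr, and Zn)
Why: Negishi-type coupling of a Reformatsky reagent with an aryl bromide; the bulky biarylphosphine allows zerovalent palladium to insert into the di-ortho-substituted C–Br bond, and the neutral zinc enolate tolerates the silyl and benzyl ethers.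

Step 5
Reactants: 6 methyl 2-[2-(tert-butyldimethylsilyloxymethyl)-4,6-bis(4-methoxybenzyloxy)phenyl]acetate
Product: 7 methyl 2-[3-bromo-2-(tert-butyldimethylsilyloxymethyl)-4,6-bis(4-methoxybenzyloxy)phenyl]acetate
Conditions: NBS (1.0 equiv), MeCN, 0 °C
Reagents that add atoms: N-bromosuccinimide, O=C1CCC(=O)N1Br
Why: Second electrophilic bromination with the same preference as in step 2: A4 is para to the A1 ether and ortho to the A3 ether, whereas A2 lies between two ether groups; the resorcinol ring is far more activated than the anisole rings of the PMB groups.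

Step 6
Reactants: 7 methyl 2-[3-bromo-2-(tert-butyldimethylsilyloxymethyl)-4,6-bis(4-methoxybenzyloxy)phenyl]acetate
Product: 8 methyl 2-[3-bromo-2-(tert-butyldimethylsilyloxymethyl)-4,6-bis(4-methoxybenzyloxy)phenyl]-2-diazoacetate
Conditions: 4-AcNHC6H4SO2N3, DBU, MeCN, 0 °C → rt
Reagents that add atoms: 4-acetamidobenzenesulfonyl azide, CC(=O)Nc1ccc(cc1)S(=O)(=O)N=[N+]=[N-]
Why: Regitz diazo transfer to the aryl acetate enolate formed by DBU, the usual entry to aryl diazoacetates.

Step 7
Reactants: 8 methyl 2-[3-bromo-2-(tert-butyldimethylsilyloxymethyl)-4,6-bis(4-methoxybenzyloxy)phenyl]-2-diazoacetate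
Product: 9 methyl (2S,3R)-5-bromo-4-(tert-butyldimethylsilyloxymethyl)-6-(4-methoxybenzyloxy)-2-(4-methoxyphenyl)-2,3-dihydro-1-benzofuran-3-carboxylate (cis)
Conditions: Rh2(PTTL)4 (1 mol %, enantiomer chosen for the (2S,3R) ester), PhMe, −60 °C
Reagents that add atoms: none
Why: Intramolecular 1,5 C–H insertion of the rhodium carbene into the benzylic C–H of the ortho PMB ether forms the Ca–Cb bond and the furan, a reaction known for methyl 2-(2-benzyloxyphenyl)-2-diazoacetates, which give cis esters. Ca is set by the chiral carboxylate ligands of the catalyst. Insertion at the silyloxymethyl group would give a four-membered ring, and silyl ether oxygens are poor ylide formers.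

Step 8
Reactants: 9 cis ester, as named in step 7
Product: 10 methyl (2S,3S)-5-bromo-4-(tert-butyldimethylsilyloxymethyl)-6-(4-methoxybenzyloxy)-2-(4-methoxyphenyl)-2,3-dihydro-1-benzofuran-3-carboxylate (trans)
Conditions: NaOMe, MeOH–THF, rt
Reagents that add atoms: none
Why: The ester enolate equilibrates C3 (Cb) to the thermodynamically preferred trans isomer. Ca is not affected, because loss of the phenoxide by β-elimination would be the reverse of a 5-endo-trig closure and is stereoelectronically disfavoured.

Step 9
Reactants: 10 trans ester, as named in step 8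
Product: 12 (2S,3S)-5-bromo-4-(tert-butyldimethylsilyloxymethyl)-3-ethynyl-6-(4-methoxybenzyloxy)-2-(4-methoxyphenyl)-2,3-dihydro-1-benzofuran, via trans aldehyde 11 (not isolated)
Conditions: i-Bu2AlH, CH2Cl2, −78 °C; MeOH; then K2CO3, dimethyl (1-diazo-2-oxopropyl)phosphonate, MeOH, 0 °C → rt
Reagents that add atoms: dimethyl (1-diazo-2-oxopropyl)phosphonate (Ohira–Bestmann reagent), COP(=O)(OC)C(=[N+]=[N-])C(C)=O
Why: At −78 °C the reduction stops at the aluminium hemiacetal, which releases aldehyde 11 on methanolysis; 11 is homologated at once by Seyferth–Gilbert reaction with the Ohira–Bestmann reagent (a one-pot ester-to-alkyne protocol). Enolisation of 11 can only return the favoured trans isomer, and ring opening is disfavoured for the reason given in step 8.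

Step 10
Reactants: 12 alkyne, as named in step 9; 13 2,4-dimethoxybenzaldehyde
Product: 15 3-[(2S,3S)-5-bromo-4-(tert-butyldimethylsilyloxymethyl)-6-(4-methoxybenzyloxy)-2-(4-methoxyphenyl)-2,3-dihydro-1-benzofuran-3-yl]-1-(2,4-dimethoxyphenyl)prop-2-yn-1-ol (both carbinol epimers), via bromomagnesium acetylide 14 (not isolated)
Conditions: EtMgBr, THF, 0 °C → rt; then 13, 0 °C; aq. NH4Cl
Reagents that add atoms: none
Why: EtMgBr deprotonates the terminal alkyne without exchanging with the aryl bromide, and the acetylide adds to the aldehyde. The new carbinol centre is removed in step 11.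

Step 11
Reactants: 15 propargylic alcohol, as named in step 10
Product: 16 3-[(2S,3S)-5-bromo-4-(tert-butyldimethylsilyloxymethyl)-6-(4-methoxybenzyloxy)-2-(4-methoxyphenyl)-2,3-dihydro-1-benzofuran-3-yl]-1-(2,4-dimethoxyphenyl)prop-2-yn-1-one
Conditions: MnO2, CH2Cl2, rt
Reagents that add atoms: none
Why: MnO2 oxidises the doubly activated (propargylic and benzylic) alcohol under neutral conditions, so the acidic Cb–H of the ynone is not exposed to base.

Step 12
Reactants: 17 methyl (E)-3-methoxybut-2-enoate
Product: 18 1,3-dimethoxy-1-(trimethylsilyloxy)buta-1,3-diene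
Conditions: LiN(i-Pr)2, THF, −78 °C; Me3SiCl; distilled, used fresh
Reagents that add atoms: chlorotrimethylsilane, C[Si](C)(C)Cl
Why: γ-Deprotonation of the β-methoxy enoate gives the extended enolate, and O-silylation gives the ketene acetal diene.

Step 13
Reactants: 16 ynone, as named in step 11; 18 1,3-dimethoxy-1-(trimethylsilyloxy)buta-1,3-diene
Product: 21 {2-[(2S,3S)-5-bromo-4-(tert-butyldimethylsilyloxymethyl)-6-(4-methoxybenzyloxy)-2-(4-methoxyphenyl)-2,3-dihydro-1-benzofuran-3-yl]-6-hydroxy-4-methoxyphenyl}(2,4-dimethoxyphenyl)methanone, via cyclohexa-1,4-diene cycloadduct 19 (not isolated), via aryl trimethylsilyl ether 20 (not isolated)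
Conditions: 18 (3 equiv), PhMe, 90 °C, sealed tube; then SiO2, CH2Cl2, rt
Reagents that add atoms: none
Why: The electron-rich ketene acetal diene 18 adds to the electron-poor alkyne of 16 in a concerted, asynchronous [4+2] cycloaddition: the unsubstituted diene terminus, which has the largest HOMO coefficient, bonds to the ynone β-carbon (the carbon attached to Cb) and the acetal carbon bonds to the α-carbon, giving the cyclohexa-1,4-diene 19. 19 aromatises by loss of methanol from the mixed acetal carbon to the aryl silyl ether 20, and SiO2 removes the silyl group to leave phenol 21, hydrogen-bonded to the ketone. The closest known reaction type is the Diels–Alder benzannulation of 1-alkoxy-1-silyloxy-3-alkoxybutadienes with acetylenic ketones and esters to 2-acyl resorcinol monoethers. Ring B is closed in a six-membered [4+2] mode that forms B1–B2 and B5–B6; no stereocentre is created, and the sp3 acetal carbon of 19 disappears on aromatisation. The step needs regioselectivity, which the 1,3-dioxygenation of the diene and the polarisation of the ynone secure (B5–OH next to the acyl group, B3–OMe para to it). It also needs Ca and Cb to stay untouched, and the neutral thermal conditions avoid the base-induced shift of the ynone to an allenone through the acidic Cb–H. The linear alkyne holds the bulky dihydrofuran away from the bond-forming termini.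

Step 14
Reactants: 21 hydroxy ketone, as named in step 13
Product: 22 {2-[(2S,3S)-5-bromo-4-(tert-butyldimethylsilyloxymethyl)-6-(4-methoxybenzyloxy)-2-(4-methoxyphenyl)-2,3-dihydro-1-benzofuran-3-yl]-4,6-dimethoxyphenyl}(2,4-dimethoxyphenyl)methanone
Conditions: MeI, K2CO3, DMF, 40 °C
Reagents that add atoms: iodomethane, CI
Why: Williamson methylation of the chelated ortho-hydroxy ketone; the acidic phenol must be capped before the organosamarium step.

Step 15
Reactants: 22 silyl ether ketone, as named in step 14
Product: 23 {2-[(2S,3S)-5-bromo-4-(bromomethyl)-6-(4-methoxybenzyloxy)-2-(4-methoxyphenyl)-2,3-dihydro-1-benzofuran-3-yl]-4,6-dimethoxyphenyl}(2,4-dimethoxyphenyl)methanone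
Conditions: Ph3PBr2, CH2Cl2, 0 °C → rt
Reagents that add atoms: dibromotriphenylphosphorane, BrP(Br)(c1ccccc1)(c1ccccc1)c1ccccc1
Why: The bromophosphonium ion activates the silyl ether oxygen and bromide displaces it, which converts primary silyl ethers directly into bromides under neutral conditions. Aryl ethers and the non-enolisable diaryl ketone do not react.

Step 16
Reactants: 23 benzylic bromide, as named in step 15
Product: 24 core tertiary alcohol: (Ca S, Cb S) core with OH and 2,4-dimethoxyphenyl on Cc (Cc configuration not defined), Br on A4, PMB ether on A3, methyl ethers on B3, B5 and the Ca aryl group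
Conditions: SmI2 (2.5 equiv), THF (high dilution), −78 °C → rt; aq. NH4Cl
Reagents that add atoms: none
Why: Samarium Barbier reaction: SmI2 reduces the benzylic bromide (or the diaryl ketone to its ketyl), and the carbon nucleophile adds to the carbonyl group held close by the Cb hinge, forming the Cf–Cc bond and the seven-membered ring. Aryl bromides are inert to SmI2 in THF without HMPA. The carbinol configuration is irrelevant because Cc is planarised in step 17.

Step 17
Reactants: 24 core tertiary alcohol, as described in step 16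
Product: 26 core bromide: (Ca S, Cb S, Cc S) core with H and 2,4-dimethoxyphenyl on Cc, Br on A4, PMB ether on A3, via diarylcarbenium ion 25 (not isolated)
Conditions: Et3SiH (10 equiv), CF3CO2H (5 equiv), CH2Cl2, −40 → 0 °C
Reagents that add atoms: none
Why: Ionic hydrogenation: the carbinol, flanked by two ortho/para-methoxylated arenes, ionises to cation 25 at low temperature, where the PMB ether and the dihydrofuran should survive, and Et3SiH delivers hydride. In the folded dibenzocycloheptadiene, hydride delivery on the concave face should let ring C swing into the pseudo-axial position on the convex face, syn to Cb–H. Attack on the other face would push ring C into the plane of ring B against the B5 methoxy group (allylic 1,3-strain), so the (S) epimer is expected as both the kinetic and the more stable product.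

Step 18
Reactants: 26 core bromide, as described in step 17; 27 3,5-dimethoxybenzonitrile
Product: 30 core hydrazone: 26 with Br on A4 replaced by C(=N–NH2)(3,5-dimethoxyphenyl), via aryllithium 28 (not isolated), via N-unsubstituted ketimine 29 (not isolated)
Conditions: t-BuLi (2.1 equiv), THF, −78 °C; 27, −78 → 0 °C; then AcOH, N2H4·H2O, EtOH, 60 °C
Reagents that add atoms: hydrazine (as hydrate), NN
Why: Bromine–lithium exchange at −78 °C is faster than any deprotonation, and the hindered aryllithium 28 adds once to the non-enolisable nitrile. The N–H ketimine 29 then exchanges ammonia for hydrazine (transimination), which avoids condensing hydrazine with a di-ortho-substituted diaryl ketone.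

Step 19
Reactants: 30 core hydrazone, as described in step 18
Product: 32 octamethyl ether of the target with a cis second furan (Ca S, Cb S, Cc S, Cd R, Ce S), via diaryldiazomethane 31 (not isolated)
Conditions: MnO2, CH2Cl2, 0 °C; filter; Rh2(R-PTAD)4 (1 mol %), CH2Cl2, 0 °C → rt
Reagents that add atoms: none
Why: MnO2 dehydrogenates the hydrazone to the diazo compound 31, and Rh2(R-PTAD)4 turns it into a donor/donor carbene that inserts into the benzylic C–H of the ortho PMB ether (1,5-insertion, Cd–Ce bond). This is the known route from 2-benzyloxybenzophenone hydrazones to cis-2,3-diaryl-2,3-dihydrobenzofurans. Cd is set by the catalyst because the existing centres are remote, and the only other C–H bonds within reach (on Cf) would give a four-membered ring.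

Step 20
Reactants: 32 cis compound, as described in step 19
Product: 33 octamethyl ether of the target (Ca S, Cb S, Cc S, Cd R, Ce R)
Conditions: CF3CO2H–CH2Cl2 (1:10), 0 °C → rt
Reagents that add atoms: none
Why: Acid reversibly ionises the Ce–O bond to the 4-methoxybenzylic cation, which recloses on the tethered phenol to the more stable trans dihydrofuran (thermodynamic control; Cd is not involved). The first furan is already trans and returns unchanged from the same equilibrium.

Step 21
Reactants: 33 octamethyl ether, as described in step 20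
Product: 34 target CNP0154047.3 (Ca S, Cb S, Cc S, Cd R, Ce R)
Conditions: BBr3 (excess), CH2Cl2, −78 → 0 °C; then MeOH, H2O
Reagents that add atoms: none
Why: BBr3 cleaves all eight aryl methyl ethers by complexation and bromide attack on the methyl groups. Both dihydrofurans are in their stable trans form, so any transient ionisation at Ca or Ce returns the same isomers.

## Compound list

1 | 3,5-dihydroxybenzyl alcohol | OCc1cc(O)cc(O)c1 | starting material
2 | 4-methoxybenzyl chloride | COc1ccc(CCl)cc1 | starting material
3 | [3,5-bis(4-methoxybenzyloxy)phenyl]methanol | OCc1cc(OCc2ccc(OC)cc2)cc(OCc2ccc(OC)cc2)c1 | intermediate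
4 | [2-bromo-3,5-bis(4-methoxybenzyloxy)phenyl]methanol | OCc1cc(OCc2ccc(OC)cc2)cc(OCc2ccc(OC)cc2)c1Br | intermediate
5 | [2-bromo-3,5-bis(4-methoxybenzyloxy)benzyloxy](tert-butyl)dimethylsilane | CC(C)(C)[Si](C)(C)OCc1cc(OCc2ccc(OC)cc2)cc(OCc2ccc(OC)cc2)c1Br | intermediate
6 | methyl 2-[2-(tert-butyldimethylsilyloxymethyl)-4,6-bis(4-methoxybenzyloxy)phenyl]acetate | COC(=O)Cc1c(CO[Si](C)(C)C(C)(C)C)cc(OCc2ccc(OC)cc2)cc1OCc1ccc(OC)cc1 | intermediate
7 | methyl 2-[3-bromo-2-(tert-butyldimethylsilyloxymethyl)-4,6-bis(4-methoxybenzyloxy)phenyl]acetate | COC(=O)Cc1c(CO[Si](C)(C)C(C)(C)C)c(Br)c(OCc2ccc(OC)cc2)cc1OCc1ccc(OC)cc1 | intermediate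
8 | methyl 2-[3-bromo-2-(tert-butyldimethylsilyloxymethyl)-4,6-bis(4-methoxybenzyloxy)phenyl]-2-diazoacetate | COC(=O)C(=[N+]=[N-])c1c(CO[Si](C)(C)C(C)(C)C)c(Br)c(OCc2ccc(OC)cc2)cc1OCc1ccc(OC)cc1 | intermediate
9 | methyl (2S,3R)-5-bromo-4-(tert-butyldimethylsilyloxymethyl)-6-(4-methoxybenzyloxy)-2-(4-methoxyphenyl)-2,3-dihydro-1-benzofuran-3-carboxylate (cis) | COc1ccc([C@H]2Oc3cc(OCc4ccc(OC)cc4)c(Br)c(CO[Si](C)(C)C(C)(C)C)c3[C@H]2C(=O)OC)cc1 | intermediate
10 | methyl (2S,3S)-5-bromo-4-(tert-butyldimethylsilyloxymethyl)-6-(4-methoxybenzyloxy)-2-(4-methoxyphenyl)-2,3-dihydro-1-benzofuran-3-carboxylate (trans) | COc1ccc([C@H]2Oc3cc(OCc4ccc(OC)cc4)c(Br)c(CO[Si](C)(C)C(C)(C)C)c3[C@@H]2C(=O)OC)cc1 | intermediate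
11 | (2S,3S)-5-bromo-4-(tert-butyldimethylsilyloxymethyl)-6-(4-methoxybenzyloxy)-2-(4-methoxyphenyl)-2,3-dihydro-1-benzofuran-3-carbaldehyde | COc1ccc([C@H]2Oc3cc(OCc4ccc(OC)cc4)c(Br)c(CO[Si](C)(C)C(C)(C)C)c3[C@@H]2C=O)cc1 | intermediate (not isolated)
12 | (2S,3S)-5-bromo-4-(tert-butyldimethylsilyloxymethyl)-3-ethynyl-6-(4-methoxybenzyloxy)-2-(4-methoxyphenyl)-2,3-dihydro-1-benzofuran | COc1ccc([C@H]2Oc3cc(OCc4ccc(OC)cc4)c(Br)c(CO[Si](C)(C)C(C)(C)C)c3[C@@H]2C#C)cc1 | intermediate
13 | 2,4-dimethoxybenzaldehyde | COc1ccc(C=O)c(OC)c1 | starting material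
14 | bromomagnesium acetylide of 12 | COc1ccc([C@H]2Oc3cc(OCc4ccc(OC)cc4)c(Br)c(CO[Si](C)(C)C(C)(C)C)c3[C@@H]2C#C[Mg]Br)cc1 | intermediate (not isolated)
15 | 3-[(2S,3S)-5-bromo-4-(tert-butyldimethylsilyloxymethyl)-6-(4-methoxybenzyloxy)-2-(4-methoxyphenyl)-2,3-dihydro-1-benzofuran-3-yl]-1-(2,4-dimethoxyphenyl)prop-2-yn-1-ol (both carbinol epimers) | COc1ccc([C@H]2Oc3cc(OCc4ccc(OC)cc4)c(Br)c(CO[Si](C)(C)C(C)(C)C)c3[C@@H]2C#CC(O)c2ccc(OC)cc2OC)cc1 | intermediate
16 | 3-[(2S,3S)-5-bromo-4-(tert-butyldimethylsilyloxymethyl)-6-(4-methoxybenzyloxy)-2-(4-methoxyphenyl)-2,3-dihydro-1-benzofuran-3-yl]-1-(2,4-dimethoxyphenyl)prop-2-yn-1-one | COc1ccc([C@H]2Oc3cc(OCc4ccc(OC)cc4)c(Br)c(CO[Si](C)(C)C(C)(C)C)c3[C@@H]2C#CC(=O)c2ccc(OC)cc2OC)cc1 | intermediate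
17 | methyl (E)-3-methoxybut-2-enoate | CO/C(C)=C/C(=O)OC | starting material
18 | 1,3-dimethoxy-1-(trimethylsilyloxy)buta-1,3-diene | C=C(OC)C=C(OC)O[Si](C)(C)C | intermediate
19 | cyclohexa-1,4-diene cycloadduct of 16 and 18 (acetal carbon configuration not defined) | COc1ccc([C@H]2Oc3cc(OCc4ccc(OC)cc4)c(Br)c(CO[Si](C)(C)C(C)(C)C)c3[C@@H]2C2=C(C(=O)c3ccc(OC)cc3OC)C(OC)(O[Si](C)(C)C)C=C(OC)C2)cc1 | intermediate (not isolated)
20 | trimethylsilyl ether of 21 | COc1ccc([C@H]2Oc3cc(OCc4ccc(OC)cc4)c(Br)c(CO[Si](C)(C)C(C)(C)C)c3[C@@H]2c2cc(OC)cc(O[Si](C)(C)C)c2C(=O)c2ccc(OC)cc2OC)cc1 | intermediate (not isolated)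
21 | {2-[(2S,3S)-5-bromo-4-(tert-butyldimethylsilyloxymethyl)-6-(4-methoxybenzyloxy)-2-(4-methoxyphenyl)-2,3-dihydro-1-benzofuran-3-yl]-6-hydroxy-4-methoxyphenyl}(2,4-dimethoxyphenyl)methanone | COc1ccc([C@H]2Oc3cc(OCc4ccc(OC)cc4)c(Br)c(CO[Si](C)(C)C(C)(C)C)c3[C@@H]2c2cc(OC)cc(O)c2C(=O)c2ccc(OC)cc2OC)cc1 | intermediate
22 | {2-[(2S,3S)-5-bromo-4-(tert-butyldimethylsilyloxymethyl)-6-(4-methoxybenzyloxy)-2-(4-methoxyphenyl)-2,3-dihydro-1-benzofuran-3-yl]-4,6-dimethoxyphenyl}(2,4-dimethoxyphenyl)methanone | COc1ccc([C@H]2Oc3cc(OCc4ccc(OC)cc4)c(Br)c(CO[Si](C)(C)C(C)(C)C)c3[C@@H]2c2cc(OC)cc(OC)c2C(=O)c2ccc(OC)cc2OC)cc1 | intermediate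
23 | {2-[(2S,3S)-5-bromo-4-(bromomethyl)-6-(4-methoxybenzyloxy)-2-(4-methoxyphenyl)-2,3-dihydro-1-benzofuran-3-yl]-4,6-dimethoxyphenyl}(2,4-dimethoxyphenyl)methanone | COc1ccc([C@H]2Oc3cc(OCc4ccc(OC)cc4)c(Br)c(CBr)c3[C@@H]2c2cc(OC)cc(OC)c2C(=O)c2ccc(OC)cc2OC)cc1 | intermediate
24 | core tertiary alcohol (Ca S, Cb S; OH and 2,4-dimethoxyphenyl on Cc, configuration not defined; Br on A4; PMB ether on A3) | COc1ccc([C@H]2Oc3cc(OCc4ccc(OC)cc4)c(Br)c4c3[C@@H]2c2cc(OC)cc(OC)c2C(O)(c2ccc(OC)cc2OC)C4)cc1 | intermediate
25 | diarylcarbenium ion at Cc derived from 24 | COc1ccc([C@H]2Oc3cc(OCc4ccc(OC)cc4)c(Br)c4c3[C@@H]2c2cc(OC)cc(OC)c2[C+](c2ccc(OC)cc2OC)C4)cc1 | intermediate (not isolated)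
26 | core bromide (Ca S, Cb S, Cc S; H and 2,4-dimethoxyphenyl on Cc; Br on A4; PMB ether on A3) | COc1ccc([C@H]2Oc3cc(OCc4ccc(OC)cc4)c(Br)c4c3[C@@H]2c2cc(OC)cc(OC)c2[C@H](c2ccc(OC)cc2OC)C4)cc1 | intermediate
27 | 3,5-dimethoxybenzonitrile | COc1cc(C#N)cc(OC)c1 | starting material
28 | aryllithium from 26 (Li on A4) | COc1ccc([C@H]2Oc3cc(OCc4ccc(OC)cc4)c([Li])c4c3[C@@H]2c2cc(OC)cc(OC)c2[C@H](c2ccc(OC)cc2OC)C4)cc1 | intermediate (not isolated)
29 | N-unsubstituted ketimine (A4–C(=NH)–3,5-dimethoxyphenyl) | COc1ccc([C@H]2Oc3cc(OCc4ccc(OC)cc4)c(C(=N)c5cc(OC)cc(OC)c5)c4c3[C@@H]2c2cc(OC)cc(OC)c2[C@H](c2ccc(OC)cc2OC)C4)cc1 | intermediate (not isolated)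
30 | core hydrazone (A4–C(=N–NH2)–3,5-dimethoxyphenyl) | COc1ccc([C@H]2Oc3cc(OCc4ccc(OC)cc4)c(C(=NN)c5cc(OC)cc(OC)c5)c4c3[C@@H]2c2cc(OC)cc(OC)c2[C@H](c2ccc(OC)cc2OC)C4)cc1 | intermediate
31 | diaryldiazomethane from 30 | COc1ccc([C@H]2Oc3cc(OCc4ccc(OC)cc4)c(C(=[N+]=[N-])c5cc(OC)cc(OC)c5)c4c3[C@@H]2c2cc(OC)cc(OC)c2[C@H](c2ccc(OC)cc2OC)C4)cc1 | intermediate (not isolated)
32 | octamethyl ether with cis second furan (Ca S, Cb S, Cc S, Cd R, Ce S) | COc1ccc([C@H]2Oc3cc4c(c5c3[C@@H]2c2cc(OC)cc(OC)c2[C@H](c2ccc(OC)cc2OC)C5)[C@@H](c2cc(OC)cc(OC)c2)[C@@H](c2ccc(OC)cc2)O4)cc1 | intermediate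
33 | octamethyl ether of the target (Ca S, Cb S, Cc S, Cd R, Ce R) | COc1ccc([C@H]2Oc3cc4c(c5c3[C@@H]2c2cc(OC)cc(OC)c2[C@H](c2ccc(OC)cc2OC)C5)[C@@H](c2cc(OC)cc(OC)c2)[C@H](c2ccc(OC)cc2)O4)cc1 | intermediate
34 | CNP0154047.3 (Ca S, Cb S, Cc S, Cd R, Ce R) | Oc1ccc([C@H]2Oc3cc4c(c5c3[C@@H]2c2cc(O)cc(O)c2[C@H](c2ccc(O)cc2O)C5)[C@@H](c2cc(O)cc(O)c2)[C@H](c2ccc(O)cc2)O4)cc1 | target

## Step count and least certain steps

Total: 21 steps. Longest linear sequence: 20 steps (steps 1–11 and 13–21); step 12 is a one-step side branch.

**Step 13 (key step).** The cycloaddition may be slow at the alkyne terminus next to the bulky Cb, so that the diene decomposes at the temperature needed, or the ynone may isomerise to the allenone through the acidic Cb–H during prolonged heating. The fallback keeps the same ring-B construction but uses a smaller, more electrophilic dienophile and completes the aryl ketone afterwards. It sets out from alkyne 12: the acetylide 14 is formylated with DMF (acidic reverse quench) to the ynal F1. F1 reacts with diene 18 (PhMe, 60 °C; SiO2) to give the salicylaldehyde F2, which is methylated (MeI, K2CO3) to the dimethoxy aldehyde F3. Addition of 2,4-dimethoxyphenylmagnesium bromide gives the diaryl carbinol F4, and MnO2 oxidation of F4 returns to the route at 22.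

**Step 17.** Hydride may be delivered to the wrong face of cation 25, since the facial preference rests on a conformational argument. The acid may also cleave the PMB ether, which would cost only a re-alkylation of the A3 phenol with 2 and K2CO3. The fallback replaces substrate-controlled capture of a cation by catalyst-controlled syn hydrogenation. It sets out from 24, which is dehydrated with the Burgess reagent (PhMe, 50 °C) to the triaryl cycloheptene F5. F5 is hydrogenated with a chiral iridium N,P-catalyst of the type [Ir(cod)(t-Bu-PHOX)][B(3,5-(CF3)2C6H3)4] (H2, CH2Cl2), a known way to set diarylmethine centres from trisubstituted 1,1-diaryl alkenes. Both ligand enantiomers are available, the aryl bromide and the PMB ether are spared, and the sequence comes back at 26.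

**Step 16.** Premature reduction may win over C–C bond formation: the benzylsamarium or the ketyl may be protonated, because the di-ortho-substituted diaryl ketone is a poor electrophile and the ring is seven-membered. The fallback is a carbonyl–carbonyl coupling, which is less sensitive to hindrance. It sets out from 22: Bu4NF gives the benzylic alcohol F6, MnO2 gives the keto aldehyde F7, and intramolecular McMurry coupling (TiCl4, Zn, pyridine, THF, reflux) closes the ring to the cycloheptene F5 described under step 17. Protonation of F5 under the conditions of step 17 gives cation 25, so the sequence returns to the route at 26.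

**Step 7.** Enantioselectivity and cis selectivity may be eroded, because the second ortho substituent twists the aryl ring out of conjugation with the carbene and makes it less selective. The fallback gives up catalyst control for resolution. It sets out from 8: Rh2(OAc)4 (CH2Cl2, rt) gives the racemic cis ester F8, and NaOMe in MeOH followed by aqueous LiOH gives the racemic trans acid F9. F9 is resolved through its salt with the enantiomer of 1-phenylethylamine that gives the (2S,3S) acid F10 (or on a chiral stationary phase), and methylation (MeI, K2CO3, DMF) returns to the route at 10.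

**Step 19.** Azine formation or carbene dimerisation may compete, and catalyst control may be weak, because the carbene carbon sits between two ortho substituents on a large chiral substrate. The fallback uses anionic ring closure and accepts a separation. It sets out from 26: step 18 is run to the ketimine 29, which is hydrolysed in the work-up (aq. HCl, THF, 50 °C) to the diaryl ketone F11. LiN(i-Pr)2 (THF, −78 → 0 °C) deprotonates the PMB methylene, and the carbanion adds to the ketone to give the 3-hydroxy dihydrofuran F12. Et3SiH–CF3CO2H, followed by longer exposure to the acid as in step 20, gives 33 together with its trans diastereomer F13 (Cd S, Ce S). The two are expected in comparable amounts because the remote centres exert little bias, and they are separated by chromatography. The sequence comes back at 33.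

## Further compounds

F1 | step 13 | 3-[(2S,3S)-5-bromo-4-(tert-butyldimethylsilyloxymethyl)-6-(4-methoxybenzyloxy)-2-(4-methoxyphenyl)-2,3-dihydro-1-benzofuran-3-yl]prop-2-ynal | COc1ccc([C@H]2Oc3cc(OCc4ccc(OC)cc4)c(Br)c(CO[Si](C)(C)C(C)(C)C)c3[C@@H]2C#CC=O)cc1
F2 | step 13 | 2-[(2S,3S)-5-bromo-4-(tert-butyldimethylsilyloxymethyl)-6-(4-methoxybenzyloxy)-2-(4-methoxyphenyl)-2,3-dihydro-1-benzofuran-3-yl]-6-hydroxy-4-methoxybenzaldehyde | COc1ccc([C@H]2Oc3cc(OCc4ccc(OC)cc4)c(Br)c(CO[Si](C)(C)C(C)(C)C)c3[C@@H]2c2cc(OC)cc(O)c2C=O)cc1
F3 | step 13 | 2-[(2S,3S)-5-bromo-4-(tert-butyldimethylsilyloxymethyl)-6-(4-methoxybenzyloxy)-2-(4-methoxyphenyl)-2,3-dihydro-1-benzofuran-3-yl]-4,6-dimethoxybenzaldehyde | COc1ccc([C@H]2Oc3cc(OCc4ccc(OC)cc4)c(Br)c(CO[Si](C)(C)C(C)(C)C)c3[C@@H]2c2cc(OC)cc(OC)c2C=O)cc1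
F4 | step 13 | {2-[(2S,3S)-5-bromo-4-(tert-butyldimethylsilyloxymethyl)-6-(4-methoxybenzyloxy)-2-(4-methoxyphenyl)-2,3-dihydro-1-benzofuran-3-yl]-4,6-dimethoxyphenyl}(2,4-dimethoxyphenyl)methanol (both carbinol epimers) | COc1ccc([C@H]2Oc3cc(OCc4ccc(OC)cc4)c(Br)c(CO[Si](C)(C)C(C)(C)C)c3[C@@H]2c2cc(OC)cc(OC)c2C(O)c2ccc(OC)cc2OC)cc1
F5 | step 17 | triaryl cycloheptene (Ca S, Cb S; Cc=Cf double bond; Br on A4; PMB ether on A3) | COc1ccc([C@H]2Oc3cc(OCc4ccc(OC)cc4)c(Br)c4c3[C@@H]2c2cc(OC)cc(OC)c2C(c2ccc(OC)cc2OC)=C4)cc1
F6 | step 16 | {2-[(2S,3S)-5-bromo-4-(hydroxymethyl)-6-(4-methoxybenzyloxy)-2-(4-methoxyphenyl)-2,3-dihydro-1-benzofuran-3-yl]-4,6-dimethoxyphenyl}(2,4-dimethoxyphenyl)methanone | COc1ccc([C@H]2Oc3cc(OCc4ccc(OC)cc4)c(Br)c(CO)c3[C@@H]2c2cc(OC)cc(OC)c2C(=O)c2ccc(OC)cc2OC)cc1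
F7 | step 16 | (2S,3S)-5-bromo-3-[2-(2,4-dimethoxybenzoyl)-3,5-dimethoxyphenyl]-6-(4-methoxybenzyloxy)-2-(4-methoxyphenyl)-2,3-dihydro-1-benzofuran-4-carbaldehyde | COc1ccc([C@H]2Oc3cc(OCc4ccc(OC)cc4)c(Br)c(C=O)c3[C@@H]2c2cc(OC)cc(OC)c2C(=O)c2ccc(OC)cc2OC)cc1
F8 | step 7 | racemic cis methyl 5-bromo-4-(tert-butyldimethylsilyloxymethyl)-6-(4-methoxybenzyloxy)-2-(4-methoxyphenyl)-2,3-dihydro-1-benzofuran-3-carboxylate | COc1ccc(C2Oc3cc(OCc4ccc(OC)cc4)c(Br)c(CO[Si](C)(C)C(C)(C)C)c3C2C(=O)OC)cc1
F9 | step 7 | racemic trans 5-bromo-4-(tert-butyldimethylsilyloxymethyl)-6-(4-methoxybenzyloxy)-2-(4-methoxyphenyl)-2,3-dihydro-1-benzofuran-3-carboxylic acid | COc1ccc(C2Oc3cc(OCc4ccc(OC)cc4)c(Br)c(CO[Si](C)(C)C(C)(C)C)c3C2C(=O)O)cc1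
F10 | step 7 | (2S,3S)-5-bromo-4-(tert-butyldimethylsilyloxymethyl)-6-(4-methoxybenzyloxy)-2-(4-methoxyphenyl)-2,3-dihydro-1-benzofuran-3-carboxylic acid | COc1ccc([C@H]2Oc3cc(OCc4ccc(OC)cc4)c(Br)c(CO[Si](C)(C)C(C)(C)C)c3[C@@H]2C(=O)O)cc1
F11 | step 19 | core diaryl ketone (26 with Br on A4 replaced by 3,5-dimethoxybenzoyl) | COc1ccc([C@H]2Oc3cc(OCc4ccc(OC)cc4)c(C(=O)c5cc(OC)cc(OC)c5)c4c3[C@@H]2c2cc(OC)cc(OC)c2[C@H](c2ccc(OC)cc2OC)C4)cc1
F12 | step 19 | 3-hydroxy second furan (OH and 3,5-dimethoxyphenyl on Cd, 4-methoxyphenyl on Ce; Cd and Ce not defined) | COc1ccc([C@H]2Oc3cc4c(c5c3[C@@H]2c2cc(OC)cc(OC)c2[C@H](c2ccc(OC)cc2OC)C5)C(O)(c2cc(OC)cc(OC)c2)C(c2ccc(OC)cc2)O4)cc1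
F13 | step 19 | trans diastereomer of 33 (Ca S, Cb S, Cc S, Cd S, Ce S) | COc1ccc([C@H]2Oc3cc4c(c5c3[C@@H]2c2cc(OC)cc(OC)c2[C@H](c2ccc(OC)cc2OC)C5)[C@H](c2cc(OC)cc(OC)c2)[C@@H](c2ccc(OC)cc2)O4)cc1
A1 | alternative 1 | racemic tetramethoxy bromo dibenzocycloheptenone keto ester | COC(=O)C1c2cc(OC)cc(OC)c2C(=O)Cc2c(Br)c(OC)cc(OC)c21
A2 | alternative 1 | methyl 4-bromo-5,7-dimethoxy-2-oxoindane-1-carboxylate | COC(=O)C1C(=O)Cc2c(Br)c(OC)cc(OC)c21
A3 | alternative 1 | 3,5-dimethoxy-2-(trimethylsilyl)phenyl trifluoromethanesulfonate | COc1cc(OC)c([Si](C)(C)C)c(OS(=O)(=O)C(F)(F)F)c1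
A4 | alternative 2 | hexacyclic methyl trans-2-(4-methoxyphenyl)-2,3-dihydrobenzofuran-3-carboxylate | COc1ccc([C@H]2Oc3cc4c(c5c3[C@@H]2c2cc(OC)cc(OC)c2[C@H](c2ccc(OC)cc2OC)C5)[C@@H](C(=O)OC)[C@H](c2ccc(OC)cc2)O4)cc1
A5 | alternative 2 | ring-A-fused (2R)-2-(4-methoxyphenyl)chroman-4-one | COc1ccc([C@H]2Oc3cc4c(c5c3[C@@H]2c2cc(OC)cc(OC)c2[C@H](c2ccc(OC)cc2OC)C5)C(=O)C[C@H](c2ccc(OC)cc2)O4)cc1
A6 | alternative 3 | pentacyclic triaryl cycloheptene (A3 methyl ether) | COc1ccc([C@H]2Oc3cc(OC)c(Br)c4c3[C@@H]2c2cc(OC)cc(OC)c2C(c2ccc(OC)cc2OC)=C4)cc1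
A7 | alternative 3 | eight-membered benzylic sulfone (Cc–SO2–Cf) | COc1ccc([C@H]2Oc3cc(OC)c(Br)c4c3[C@@H]2c2cc(OC)cc(OC)c2C(c2ccc(OC)cc2OC)S(=O)(=O)C4)cc1
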